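The C16 acyl chain is cut at its unactivated C5–C6 bond. A nickel hydride-catalysed anti-Markovnikov hydroalkylation joins 1-iodoundecane to the terminal C4=C5 alkene of a pent-4-enoate. This ester already sits on the benzylic CH2O of ring A (methoxy ring) in the finished diaryl ether. H goes to C4 and undecyl to C5, so the saturated palmitate appears in one operation as the last step. The step exploits the unbranched, stereocentre-free chain. It needs no hydrogenation, which spares the hydrogenolysis-prone ring A ArCH2–O bond and leaves both phenols free. The tetra-ortho-substituted ether between rings A and B (salicylate ring) comes from a depside Smiles rearrangement, and the ring A phenol replaces a bromine.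

Key step: step 6

Remark: the target has no stereocentre and no C=C bond, so no stereocontrol is needed. Chain atoms are numbered from the palmitoyl carbonyl carbon (C1). Compounds 1, 2, 9 and 11 are taken to be catalogue chemicals.

Step 1
Reactants: 1 2,6-dihydroxy-4-methylbenzoic acid; 2 3-bromo-2-hydroxy-5-methoxybenzaldehyde
Product: 3 2-bromo-6-formyl-4-methoxyphenyl 2,6-dihydroxy-4-methylbenzoate
Conditions: (CF3CO)2O, toluene, 0 °C to rt; brief aq NaHCO3 work-up
Reagents that add atoms: none
Why: Mixed-anhydride (TFAA) esterification, the usual depside coupling and a standard answer to di-ortho-substituted benzoic acids and hindered phenols, should acylate the phenol oxygen of 2 through the acylium-like mixed anhydride of electron-rich 1, while transient O-trifluoroacetates fall off in the work-up.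

Step 2
Reactants: 3 2-bromo-6-formyl-4-methoxyphenyl 2,6-dihydroxy-4-methylbenzoate
Product: 5 methyl 2-(2-bromo-6-formyl-4-methoxyphenoxy)-6-hydroxy-4-methylbenzoate, via diaryl ether acid 4 (not isolated)
Conditions: K2CO3 (1.0 equiv), DMSO, rt to 40 °C; then MeI (1.05 equiv), rt
Reagents that add atoms: iodomethane, CI
Why: In this Smiles rearrangement of a 2-hydroxydepside a ring B phenoxide attacks the ipso carbon of ring A (activated by ortho CHO and ortho Br) through a six-membered spiro Meisenheimer adduct, the carboxylate leaves irreversibly, and under the remaining KHCO3 it is the only anion that MeI alkylates (SN2), so the chelated ring B OH stays free.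

Step 3
Reactants: 5 methyl 2-(2-bromo-6-formyl-4-methoxyphenoxy)-6-hydroxy-4-methylbenzoate
Product: 6 methyl 2-[2-bromo-6-(hydroxymethyl)-4-methoxyphenoxy]-6-hydroxy-4-methylbenzoate
Conditions: NaBH4, MeOH/THF, 0 °C
Reagents that add atoms: none
Why: Chemoselective borohydride reduction should take only the aldehyde, since the di-ortho-substituted salicylate ester, the aryl bromide and the diaryl ether are inert at 0 °C.

Step 4
Reactants: 6 methyl 2-[2-bromo-6-(hydroxymethyl)-4-methoxyphenoxy]-6-hydroxy-4-methylbenzoate
Product: 8 methyl 2-hydroxy-6-[2-hydroxy-6-(hydroxymethyl)-4-methoxyphenoxy]-4-methylbenzoate, via pinacol boronate 7 (not isolated)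
Conditions: B2pin2, XPhos Pd G2 (3 mol %), KOAc, 1,4-dioxane, 90 °C; then 30% aq H2O2, NaHCO3, THF, 0 °C to rt
Reagents that add atoms: bis(pinacolato)diboron, CC1(C)OB(OC1(C)C)B1OC(C)(C)C(C)(C)O1 (boron unit of 7); hydrogen peroxide, OO (phenol oxygen of 8)
Why: Miyaura borylation followed by peroxide ipso-hydroxylation (1,2-aryl shift from B to O) should exchange Br for OH without strong base or heat once the new phenol exists, so the methyl ester survives and the aryl group cannot wander between the two neighbouring ring A oxygens.

Step 5
Reactants: 8 methyl 2-hydroxy-6-[2-hydroxy-6-(hydroxymethyl)-4-methoxyphenoxy]-4-methylbenzoate; 9 pent-4-enoic acid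
Product: 10 methyl 2-hydroxy-6-{2-hydroxy-4-methoxy-6-[(pent-4-enoyloxy)methyl]phenoxy}-4-methylbenzoate
Conditions: PPh3, DIAD, THF, 0 °C to rt
Reagents that add atoms: none
Why: The Mitsunobu esterification turns only the aliphatic benzylic OH into an alkoxyphosphonium leaving group and only the carboxylic acid is acidic enough to serve as the nucleophile, so both phenols should stay free, as in the known chemoselective esterification of phenolic benzyl alcohols with fatty acids.

Step 6
Reactants: 10 methyl 2-hydroxy-6-{2-hydroxy-4-methoxy-6-[(pent-4-enoyloxy)methyl]phenoxy}-4-methylbenzoate; 11 1-iodoundecane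
Product: 12 betaethrin E, methyl 2-{2-[(hexadecanoyloxy)methyl]-6-hydroxy-4-methoxyphenoxy}-6-hydroxy-4-methylbenzoate
Conditions: 11 (2 equiv), NiBr2·diglyme (10 mol %), dtbbpy (15 mol %), (EtO)2MeSiH (3 equiv), Na2CO3 (2 equiv), DMA, 25 °C; aq citric acid work-up
Reagents that add atoms: none
Why: A bipyridine-ligated Ni–H, formed from the nickel salt, the hydrosilane and carbonate, inserts reversibly into the terminal C4=C5 alkene of 10 to give the primary C5–Ni alkyl, which abstracts iodine from 11, recaptures the undecyl radical and forms the C5–C6 sp3–sp3 bond by reductive elimination from a Ni(III) dialkyl. The closest known reaction type is the nickel hydride-catalysed reductive anti-Markovnikov hydroalkylation of unactivated terminal olefins with primary alkyl iodides, which runs at room temperature and accepts esters and protic groups. No ring is closed and no stereocentre is created, because the product chain is unbranched. Linear regioselectivity over branched or chain-walked products is needed, and it is secured by the monosubstituted alkene and by the preference of the bipyridine–nickel centre for the primary alkyl. Chemoselectivity for C- over O-alkylation is also needed, and it is secured by the weak, sparingly soluble base, the low temperature, the hydrogen bond of the ring B OH to its ester and the shielding of the ring A OH by the adjacent di-ortho-substituted aryloxy group, while any silyl ethers formed from the silane are cleaved in the acidic work-up. Because the chain arrives saturated, no hydrogenation follows, so the benzylic ArCH2–O bond, the diaryl ether and both esters should remain untouched.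

Compound list
1 | 2,6-dihydroxy-4-methylbenzoic acid | Cc1cc(O)c(C(=O)O)c(O)c1 | starting material
2 | 3-bromo-2-hydroxy-5-methoxybenzaldehyde | COc1cc(Br)c(O)c(C=O)c1 | starting material
3 | 2-bromo-6-formyl-4-methoxyphenyl 2,6-dihydroxy-4-methylbenzoate (depside) | Cc1cc(O)c(C(=O)Oc2c(Br)cc(OC)cc2C=O)c(O)c1 | intermediate
4 | 2-(2-bromo-6-formyl-4-methoxyphenoxy)-6-hydroxy-4-methylbenzoic acid (present as its potassium salt, not isolated) | Cc1cc(O)c(C(=O)O)c(Oc2c(Br)cc(OC)cc2C=O)c1 | intermediate
5 | methyl 2-(2-bromo-6-formyl-4-methoxyphenoxy)-6-hydroxy-4-methylbenzoate | COC(=O)c1c(O)cc(C)cc1Oc1c(Br)cc(OC)cc1C=O | intermediate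
6 | methyl 2-[2-bromo-6-(hydroxymethyl)-4-methoxyphenoxy]-6-hydroxy-4-methylbenzoate | COC(=O)c1c(O)cc(C)cc1Oc1c(Br)cc(OC)cc1CO | intermediate
7 | methyl 2-hydroxy-6-[2-(hydroxymethyl)-4-methoxy-6-(4,4,5,5-tetramethyl-1,3,2-dioxaborolan-2-yl)phenoxy]-4-methylbenzoate (not isolated) | COC(=O)c1c(O)cc(C)cc1Oc1c(B2OC(C)(C)C(C)(C)O2)cc(OC)cc1CO | intermediate
8 | methyl 2-hydroxy-6-[2-hydroxy-6-(hydroxymethyl)-4-methoxyphenoxy]-4-methylbenzoate | COC(=O)c1c(O)cc(C)cc1Oc1c(O)cc(OC)cc1CO | intermediate
9 | pent-4-enoic acid | C=CCCC(=O)O | starting material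
10 | methyl 2-hydroxy-6-{2-hydroxy-4-methoxy-6-[(pent-4-enoyloxy)methyl]phenoxy}-4-methylbenzoate | C=CCCC(=O)OCc1cc(OC)cc(O)c1Oc1cc(C)cc(O)c1C(=O)OC | intermediate
11 | 1-iodoundecane | CCCCCCCCCCCI | starting material
12 | betaethrin E, methyl 2-{2-[(hexadecanoyloxy)methyl]-6-hydroxy-4-methoxyphenoxy}-6-hydroxy-4-methylbenzoate | CCCCCCCCCCCCCCCC(=O)OCc1cc(OC)cc(O)c1Oc1cc(C)cc(O)c1C(=O)OC | target

Total step count: 6. Longest linear sequence: 6 steps (from 1 or 2 to 12).

Steps most likely to fail

Risk 1, step 6. Three things may go wrong:
- The iodide may O-alkylate the free phenols.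
- The salicylate unit may chelate and sequester nickel.
- Ni–H may move the alkene toward the ester faster than the coupling occurs.

The fallback sets out from 8 and returns at 12. It forms the same C5–C6 bond as an alkene under base-free conditions.
- Mitsunobu esterification of 8 with hex-5-enoic acid (PPh3, DIAD, THF) should give methyl 2-{2-[(hex-5-enoyloxy)methyl]-6-hydroxy-4-methoxyphenoxy}-6-hydroxy-4-methylbenzoate F1.
- Olefin cross metathesis of this ester with excess 1-dodecene (Hoveyda–Grubbs second-generation catalyst, 1,4-benzoquinone, CH2Cl2, 40 °C) should give methyl 2-{2-[((E)-hexadec-5-enoyloxy)methyl]-6-hydroxy-4-methoxyphenoxy}-6-hydroxy-4-methylbenzoate F2. It should form as an E/Z mixture, and the geometry does not matter.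
- Diimide reduction (TsNHNH2, NaOAc, THF/H2O, reflux) should saturate the alkene without touching the benzylic C–O bond and deliver 12.

Risk 2, step 2. The para-methoxy group lowers the electrophilicity of the ring A ipso carbon. Acyl–oxygen cleavage of the activated aryl ester, by hydrolysis or intermolecular acyl transfer, may therefore outrun the rearrangement.

The fallback sets out from 2, bypasses 3 and 4, and returns at 5. It reverses the polarity, so that ring B becomes the electrophile.
- Intermolecular SNAr of the phenoxide of 2 on commercial methyl 2,6-difluoro-4-methylbenzoate (COC(=O)c1c(F)cc(C)cc1F; K2CO3, DMF, 110 °C) should give methyl 2-(2-bromo-6-formyl-4-methoxyphenoxy)-6-fluoro-4-methylbenzoate F3.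
- The remaining ester-activated fluoride is then displaced by the alkoxide of 2-(methylsulfonyl)ethanol (NaH, DMF, 0 °C to rt). This should give methyl 2-(2-bromo-6-formyl-4-methoxyphenoxy)-4-methyl-6-[2-(methylsulfonyl)ethoxy]benzoate F4.
- F4 should lose the sulfonylethyl group by E1cB elimination in the same flask and release the phenol 5.

Risk 3, step 4. Oxidative addition and transmetalation at the hindered, electron-rich C–Br bond may be slow. Protodebromination may then take over.

The fallback sets out from 5, bypasses 6 and 7, and returns at 8. It forms the C–O bond directly at palladium with a hydroxide surrogate, before the aldehyde is reduced.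
- Coupling of 5 with (E)-benzaldoxime (tBuBrettPhos Pd G3, Cs2CO3, DMF, 80 °C) should give methyl 2-{2-[(E)-(benzylideneamino)oxy]-6-formyl-4-methoxyphenoxy}-6-hydroxy-4-methylbenzoate F5.
- F5 should fragment under the base to methyl 2-(2-formyl-6-hydroxy-4-methoxyphenoxy)-6-hydroxy-4-methylbenzoate F6.
- NaBH4 in MeOH at 0 °C should then give 8.

Further compounds
F1 | step 6 | methyl 2-{2-[(hex-5-enoyloxy)methyl]-6-hydroxy-4-methoxyphenoxy}-6-hydroxy-4-methylbenzoate | C=CCCCC(=O)OCc1cc(OC)cc(O)c1Oc1cc(C)cc(O)c1C(=O)OC
F2 | step 6 | methyl 2-{2-[((E)-hexadec-5-enoyloxy)methyl]-6-hydroxy-4-methoxyphenoxy}-6-hydroxy-4-methylbenzoate | CCCCCCCCCC/C=C/CCCC(=O)OCc1cc(OC)cc(O)c1Oc1cc(C)cc(O)c1C(=O)OC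
F3 | step 2 | methyl 2-(2-bromo-6-formyl-4-methoxyphenoxy)-6-fluoro-4-methylbenzoate | COC(=O)c1c(F)cc(C)cc1Oc1c(Br)cc(OC)cc1C=O
F4 | step 2 | methyl 2-(2-bromo-6-formyl-4-methoxyphenoxy)-4-methyl-6-[2-(methylsulfonyl)ethoxy]benzoate | COC(=O)c1c(OCCS(C)(=O)=O)cc(C)cc1Oc1c(Br)cc(OC)cc1C=O
F5 | step 4 | methyl 2-{2-[(E)-(benzylideneamino)oxy]-6-formyl-4-methoxyphenoxy}-6-hydroxy-4-methylbenzoate | COC(=O)c1c(O)cc(C)cc1Oc1c(O/N=C/c2ccccc2)cc(OC)cc1C=O
F6 | step 4 | methyl 2-(2-formyl-6-hydroxy-4-methoxyphenoxy)-6-hydroxy-4-methylbenzoate | COC(=O)c1c(O)cc(C)cc1Oc1c(O)cc(OC)cc1C=O
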